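## Analysis of the target

- The target is a 2,3-dihydro-1-benzofuran (O1, C2, C3, C3a, C4–C7, C7a). It carries a 3,4-dihydroxyphenyl group on C2, a 3,5-dihydroxyphenyl group on C3, a free hydroxyl on C4 and an (E)-3,4-dihydroxystyryl group on C6. Formally it is a piceatannol dimer in which the ring-fusion carbon C3a sits between two oxygen-bearing carbons.
- There are two stereocentres, C2 (S) and C3 (S). Reading the SMILES with the furan ring in the plane puts the two aryl groups on opposite faces, so the ring is 2,3-trans.
- The two centres are not equal. C2 is a benzylic ether carbon para to a phenolic oxygen; it ionises easily (para-quinone methide) and so can be equilibrated to the more stable trans arrangement. C3 is a triaryl-type methine with no epimerisation pathway, so absolute control of C3 is the real stereochemical problem.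
- The feature the route exploits: C3a is flanked by C4–OH and by C7a–O1, so the benzo ring (C3a–C7a) is symmetric about the C3a···C6 axis until O1 is tied to C2. C2 is an oxygen-bearing benzylic CH, exactly what a carbene at C3 produces by inserting into an Ar–O–CH2–Ar C–H bond.
- Sensitive groups are the two catechols (air oxidation), the E-stilbene (hydrogenation, light, strong protic acid), seven free phenols and the acid-labile C2–O1 bond.
- The difficulty is threefold: carbon substitution between the two oxygens of a 5-substituted resorcinol is disfavoured in oxidative and Friedel–Crafts chemistry, C3 has no neighbouring directing group, and seven oxygens must be unmasked without reductive conditions.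

## Retrosynthetic reasoning

**15 to 13 (C2 configuration and all O-protecting groups).** The target 15 is traced to the 2,3-cis octa-O-alkylated dihydrobenzofuran 13, which already holds C3 (S). One Lewis-acid operation has to cleave the methyl ethers and the O4 benzyl ether, and open and re-close the C2–O1 bond through para-quinone methide 14. C2 is thereby set by thermodynamics under control of C3, so the cis/trans outcome of the key step does not matter.

**13 to 11 via 12 (C2–C3 bond, furan ring, both stereocentres).** The C2–C3 bond is cut so that C3 becomes a diaryl carbene carbon and C2 the CH2 of an aryl benzyl ether. This is the one bond that joins the two stereocentres and closes the ring. Cutting here turns the product into an achiral diaryl ketone hydrazone 11 (oxidised in the flask to diazo compound 12). Because C3a has two ortho oxygens, both are given the same 3,4-dimethoxybenzyl group: one arm is the C–H donor, the other is the protecting group of C4–OH, and no regiochemical question remains. The forward reaction must deliver C3 in one absolute configuration from a catalyst alone.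

**11 to 7 and 8 via 9 and 10 (C3–aryl bond).** The hydrazone carbon is disconnected from the 3,5-dimethoxyphenyl ring: aryllithium 9 (from bromide 8) adds to nitrile 7. The resulting ketimine 10 is exchanged with hydrazine, which avoids condensation on a ketone shielded by two ortho alkoxy groups. The nitrile is chosen because it is also the activating group for the two earlier steps.

**7 to 5 and 6 (styryl C–C bond).** The stilbene is cut at the aryl–vinyl bond (Heck reaction of bromide 5 with styrene 6). It is placed before the aryllithium addition so that no aryl bromide is present to exchange with 9, and so that the key step delivers the complete carbon skeleton.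

**5 to 1 and 2 (two aryl C–O bonds).** Both ortho C–O bonds are cut back to difluoronitrile 1 and benzyl alcohol 2 (via alkoxide 3 and mono-ether 4). The nitrile activates both fluorides for SNAr and fixes the 1,2,3-pattern (O, C, O) that electrophilic chemistry on a resorcinol would not give.

## Alternatives that were turned down

**Alternative 1:** the textbook biomimetic cut of C3–C3a and C2–O1, which reduces the target to two molecules of piceatannol A1. The forward step is one-electron oxidation of A1, radical coupling of the alkene carbon of one unit to the ring carbon between the two hydroxyls of the other, and oxa-Michael closure of the quinone methide. It was turned down for these reasons: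
- The catechol ring is oxidised first, and its radical couples through the catechol oxygen and ring carbons or through the alkene carbons.
- The required partner is a radical on the resorcinol oxygen reacting at its most hindered ortho carbon, which is the least favoured regiochemistry.
- The product would be racemic and mixed with regioisomers, and the catechols over-oxidise to ortho-quinones.
- One step, but it controls neither constitution nor absolute configuration.

**Alternative 2:** dearomatisation. Only the C2–H and C3–H bonds are cut, leading to the flat 2,3-diarylbenzofuran A2. The forward step is enantioselective hydrogenation of the furan C2=C3 bond of A2 to the cis-dihydro compound, then C2 epimerisation. It was turned down for these reasons: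
- The double bond is tetrasubstituted, diaryl-substituted and shielded by the C4 oxygen substituent, the hardest case for heteroarene hydrogenation.
- The key step forms no skeletal bond, so the whole regiodefined benzofuran must be assembled first.
- Hydrogen excludes the stilbene and an aryl halide, so the styryl arm must be carried as an ester and built afterwards (reduction, oxidation, olefination).
- Hydrogenolysis of the benzylic C2–O1 bond is a further risk.

**Alternative 3:** a [4+1] cut of C2–C3 and C2–O1 that takes out C2 as a one-carbon unit. The forward step generates ortho-quinone methide A5 from benzhydrol A3 and a benzylic sulfonium ylide from salt A4; conjugate addition and ring closure with loss of dimethyl sulfide give the trans ring directly. It was turned down for these reasons: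
- C3 would be set in an intermolecular addition of a semi-stabilised ylide to a transient, very reactive quinone methide with a fast racemic background. Catalyst control in this manifold is tied to acyl-stabilised ylides.
- A3 needs metalation between two protected oxygens and deprotection before the key step, so there is no step advantage.
- The trans selectivity it offers is not needed, because C2 corrects itself.

Key step: step 4

Assumption: the absolute sense of induction of the Rh2(PTAD)4 antipodes on this di-ortho-substituted carbene is to be assigned on the first run; the route is written for the antipode that gives C3 (S).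

## Route

Step 1
Reactants: 1 4-bromo-2,6-difluorobenzonitrile; 2 (3,4-dimethoxyphenyl)methanol (2.2 equiv)
Product: 5 4-bromo-2,6-bis[(3,4-dimethoxyphenyl)methoxy]benzonitrile, via sodium (3,4-dimethoxyphenyl)methanolate 3 (not isolated), via 4-bromo-2-[(3,4-dimethoxyphenyl)methoxy]-6-fluorobenzonitrile 4 (not isolated)
Conditions: NaH (2.3 equiv), THF, 0 °C → 50 °C
Reagents that add atoms: none
Why: Double SNAr; both fluorides are ortho to the nitrile and leave through Meisenheimer adducts much faster than the para bromide, the first alkoxy group is meta to the second C–F and hardly deactivates it, and the limited amount of alkoxide should keep the C–Br bond intact.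

Step 2
Reactants: 5 4-bromo-2,6-bis[(3,4-dimethoxyphenyl)methoxy]benzonitrile; 6 4-ethenyl-1,2-dimethoxybenzene (3,4-dimethoxystyrene)
Product: 7 4-[(E)-2-(3,4-dimethoxyphenyl)ethenyl]-2,6-bis[(3,4-dimethoxyphenyl)methoxy]benzonitrile
Conditions: Pd(OAc)2 (3 mol %), P(o-tol)3 (6 mol %), Et3N, DMF, 100 °C
Reagents that add atoms: none
Why: Mizoroki–Heck reaction; the bromide is para to the nitrile and unhindered, the neutral bromide pathway should give terminal arylation, and syn insertion followed by syn β-hydride elimination sets the E alkene; nitrile and benzyl ethers are inert.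

Step 3
Reactants: 7 4-[(E)-2-(3,4-dimethoxyphenyl)ethenyl]-2,6-bis[(3,4-dimethoxyphenyl)methoxy]benzonitrile; 8 1-bromo-3,5-dimethoxybenzene
Product: 11 {2,6-bis[(3,4-dimethoxyphenyl)methoxy]-4-[(E)-2-(3,4-dimethoxyphenyl)ethenyl]phenyl}(3,5-dimethoxyphenyl)methanone hydrazone, via 3,5-dimethoxyphenyllithium 9 (not isolated), via N–H ketimine 10 (not isolated)
Conditions: 8 (1.3 equiv), n-BuLi (1.25 equiv), THF, −78 °C; then 7, −78 → 0 °C; MeOH; then N2H4·H2O (10 equiv), AcOH, EtOH, 70 °C, Ar
Reagents that add atoms: hydrazine (used as the hydrate), NN
Why: Bromine–lithium exchange gives 9, which should add once to the chelating, non-enolisable nitrile (the N-lithio ketimine is not attacked again; stilbene and ether CH2 groups are untouched at this temperature); acid-catalysed transimination of ketimine 10 by hydrazine with loss of ammonia then gives the hydrazone, under argon so that no diimide forms to reduce the alkene.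

Step 4
Reactants: 11 {2,6-bis[(3,4-dimethoxyphenyl)methoxy]-4-[(E)-2-(3,4-dimethoxyphenyl)ethenyl]phenyl}(3,5-dimethoxyphenyl)methanone hydrazone
Product: 13 (2R,3S)-2-(3,4-dimethoxyphenyl)-3-(3,5-dimethoxyphenyl)-4-[(3,4-dimethoxyphenyl)methoxy]-6-[(E)-2-(3,4-dimethoxyphenyl)ethenyl]-2,3-dihydro-1-benzofuran (2,3-cis), via diaryldiazomethane 12 (not isolated)
Conditions: MnO2 (8 equiv), CH2Cl2, 0 °C; filter; slow addition to Rh2(PTAD)4 (1 mol %, the antipode that furnishes 13), MeCN, 0 °C → rt
Reagents that add atoms: none
Why: MnO2 dehydrogenates the N–H hydrazone to diaryldiazomethane 12, and the chiral Rh(II) tetracarboxylate extrudes N2 to give a donor/donor (diaryl) Rh carbene whose low electrophilicity suppresses dimerisation and lets the intramolecular path win. The carbene carbon (future C3) inserts into a C–H bond of the ortho O–CH2–Ar group five atoms away through a concerted, asynchronous, hydride-transfer-like three-centre transition state, forming C2–C3 and closing the dihydrofuran ring as a 1,5-C–H insertion (five-membered ring; a four-membered oxonium ylide or a seven-membered arene addition is not competitive). The closest known reaction type is the Rh2(PTAD)4-catalysed enantioselective intramolecular C–H insertion of diaryl carbenes, generated from hydrazones with MnO2, into benzylic ether C–H bonds to give 2,3-cis-2,3-diaryl-2,3-dihydrobenzofurans. C3 is set by the catalyst, whose ligand wall differentiates the two faces of a carbene carrying one di-ortho-substituted and one meta-substituted aryl group; C2 is set relative to C3 (cis) because the C–H bond is delivered with the CH2 aryl group turned away from the ligand wall, and this centre is deliberately left for correction in step 5. Site selectivity, normally the main problem with two benzylic ether arms, is removed by the substrate: the two ortho O–CH2–Ar arms are interchanged by rotation about the C3a–carbene bond, so either gives 13, and the unused arm is the protecting group of C4–OH. Chemoselectivity over cyclopropanation of the remote 1,2-disubstituted stilbene (possible only between molecules) and over azine formation should follow from the five-membered intramolecular transition state, low concentration and slow addition of 12 to the catalyst.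

Step 5
Reactants: 13 (2R,3S)-2-(3,4-dimethoxyphenyl)-3-(3,5-dimethoxyphenyl)-4-[(3,4-dimethoxyphenyl)methoxy]-6-[(E)-2-(3,4-dimethoxyphenyl)ethenyl]-2,3-dihydro-1-benzofuran
Product: 15 5-[(2S,3S)-2-(3,4-dihydroxyphenyl)-6-[(E)-2-(3,4-dihydroxyphenyl)ethenyl]-4-hydroxy-2,3-dihydro-1-benzofuran-3-yl]benzene-1,3-diol, via ring-opened para-quinone methide 14 (not isolated)
Conditions: BBr3 (15 equiv), C6HMe5 (3 equiv), CH2Cl2, −78 °C → rt; MeOH, then degassed H2O, Ar
Reagents that add atoms: none
Why: BBr3 cleaves the eight aryl methyl ethers and the O4 3,4-dimethoxybenzyl ether (its cation is trapped by pentamethylbenzene) and, being the same kind of benzylic C–O bond, also opens C2–O1; on protic work-up the ring-opened material should pass through para-quinone methide 14, and either of the two equivalent flanking phenols re-closes by 5-exo-trig oxa-Michael addition to the thermodynamically preferred 2,3-trans ring, so C2 becomes S under control of C3. C3 has no acidic or ionisable bond and keeps the configuration from step 4; the C6 styryl group is remote from the C3 aryl ring, so acid-induced cyclisation onto the alkene is not available.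

## Compound list

1 | 4-bromo-2,6-difluorobenzonitrile | N#Cc1c(F)cc(Br)cc1F | starting material
2 | (3,4-dimethoxyphenyl)methanol | COc1ccc(CO)cc1OC | starting material
3 | sodium (3,4-dimethoxyphenyl)methanolate | COc1ccc(C[O-])cc1OC.[Na+] | intermediate
4 | 4-bromo-2-[(3,4-dimethoxyphenyl)methoxy]-6-fluorobenzonitrile | N#Cc1c(F)cc(Br)cc1OCc1ccc(OC)c(OC)c1 | intermediate
5 | 4-bromo-2,6-bis[(3,4-dimethoxyphenyl)methoxy]benzonitrile | N#Cc1c(OCc2ccc(OC)c(OC)c2)cc(Br)cc1OCc1ccc(OC)c(OC)c1 | intermediate
6 | 4-ethenyl-1,2-dimethoxybenzene | C=Cc1ccc(OC)c(OC)c1 | starting material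
7 | 4-[(E)-2-(3,4-dimethoxyphenyl)ethenyl]-2,6-bis[(3,4-dimethoxyphenyl)methoxy]benzonitrile | N#Cc1c(OCc2ccc(OC)c(OC)c2)cc(/C=C/c2ccc(OC)c(OC)c2)cc1OCc1ccc(OC)c(OC)c1 | intermediate
8 | 1-bromo-3,5-dimethoxybenzene | COc1cc(Br)cc(OC)c1 | starting material
9 | 3,5-dimethoxyphenyllithium | [Li]c1cc(OC)cc(OC)c1 | intermediate
10 | 1-{2,6-bis[(3,4-dimethoxyphenyl)methoxy]-4-[(E)-2-(3,4-dimethoxyphenyl)ethenyl]phenyl}-1-(3,5-dimethoxyphenyl)methanimine | N=C(c1cc(OC)cc(OC)c1)c1c(OCc2ccc(OC)c(OC)c2)cc(/C=C/c2ccc(OC)c(OC)c2)cc1OCc1ccc(OC)c(OC)c1 | intermediate
11 | {2,6-bis[(3,4-dimethoxyphenyl)methoxy]-4-[(E)-2-(3,4-dimethoxyphenyl)ethenyl]phenyl}(3,5-dimethoxyphenyl)methanone hydrazone | NN=C(c1cc(OC)cc(OC)c1)c1c(OCc2ccc(OC)c(OC)c2)cc(/C=C/c2ccc(OC)c(OC)c2)cc1OCc1ccc(OC)c(OC)c1 | intermediate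
12 | 2-[diazo(3,5-dimethoxyphenyl)methyl]-1,3-bis[(3,4-dimethoxyphenyl)methoxy]-5-[(E)-2-(3,4-dimethoxyphenyl)ethenyl]benzene | [N-]=[N+]=C(c1cc(OC)cc(OC)c1)c1c(OCc2ccc(OC)c(OC)c2)cc(/C=C/c2ccc(OC)c(OC)c2)cc1OCc1ccc(OC)c(OC)c1 | intermediate
13 | (2R,3S)-2-(3,4-dimethoxyphenyl)-3-(3,5-dimethoxyphenyl)-4-[(3,4-dimethoxyphenyl)methoxy]-6-[(E)-2-(3,4-dimethoxyphenyl)ethenyl]-2,3-dihydro-1-benzofuran | COc1cc(OC)cc([C@H]2c3c(OCc4ccc(OC)c(OC)c4)cc(/C=C/c4ccc(OC)c(OC)c4)cc3O[C@H]2c2ccc(OC)c(OC)c2)c1 | intermediate
14 | 4-[(2S)-2-(3,5-dihydroxyphenyl)-2-{2,6-dihydroxy-4-[(E)-2-(3,4-dihydroxyphenyl)ethenyl]phenyl}ethylidene]-2-hydroxycyclohexa-2,5-dien-1-one | Oc1cc(O)cc([C@H](C=C2C=CC(=O)C(O)=C2)c2c(O)cc(/C=C/c3ccc(O)c(O)c3)cc2O)c1 | intermediate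
15 | 5-[(2S,3S)-2-(3,4-dihydroxyphenyl)-6-[(E)-2-(3,4-dihydroxyphenyl)ethenyl]-4-hydroxy-2,3-dihydro-1-benzofuran-3-yl]benzene-1,3-diol | Oc1cc(O)cc([C@H]2c3c(O)cc(/C=C/c4ccc(O)c(O)c4)cc3O[C@@H]2c2ccc(O)c(O)c2)c1 | target

## Step count and risk

Total step count: 5. Longest linear sequence: 5 steps (1 → 5 → 7 → 11 → 13 → 15).

**Step 4 (key step).** The most likely failures are slow carbene formation from a di-ortho-substituted diaryldiazomethane, which favours azine formation, and eroded facial selectivity because the catalyst pocket must accept a 2,6-disubstituted aryl group. Capture of the carbene by the stilbene of a second molecule is a lesser concern.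

The fallback makes the C2–C3 bond by carbanion chemistry and takes the absolute configuration from resolution. It sets out from 7 and comes back at 13. Step 3 is run as far as ketimine 10, which is hydrolysed (1 M HCl, THF, 40 °C) to the stilbene diaryl ketone F1. KOt-Bu (THF, −40 → 0 °C) deprotonates one Ar–O–CH2–Ar arm, and the carbanion adds to the ketone (5-exo-trig) to give the racemic 3-hydroxy-2,3-dihydrobenzofuran F2. Ionic deoxygenation of this doubly benzylic tertiary alcohol (Et3SiH in excess, BF3·OEt2, CH2Cl2, −78 °C) should deliver hydride anti to the C2 aryl group and give the racemic cis compound F3. Preparative chiral SFC of F3 then provides 13.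

**Step 5.** Three tasks are loaded on one operation. Likely failures are incomplete inversion at C2 if re-closure is faster than equilibration, loss of the C3 proton from the ring-opened cation (which would erase C3), re-benzylation of the electron-rich rings by the released veratryl cation, partial demethylation, and air oxidation of the catechols on work-up.

The fallback separates the tasks. It sets out from 13 and comes back at 15. TFA (5–10 % v/v) with pentamethylbenzene in CH2Cl2 at 0 °C removes the O4 benzyl ether and equilibrates C2 through the 3,4-dimethoxybenzylic cation while all methyl ethers stay, giving the trans hexamethyl ether phenol F4. O-Demethylation of F4 (BBr3 or BCl3/n-Bu4NI, CH2Cl2, −78 → 0 °C) then gives 15 without a benzyl cation and without the need for epimerisation.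

**Step 3.** Likely failures are metalation of the ArO–CH2–Ar groups by the aryllithium followed by [1,2]-Wittig rearrangement, and incomplete exchange of the shielded ketimine with hydrazine or azine formation.

The fallback installs the aryl ketone before the benzyl ethers and makes the hydrazone by condensation. It sets out from 1 and 8 and comes back at 11. The Grignard reagent 3,5-dimethoxyphenylmagnesium bromide F5 (from 8 and Mg, THF) adds to nitrile 1, and acidic hydrolysis gives the difluoro diaryl ketone F6. Double SNAr with 2/NaH gives the bromo bis-ether ketone F7. Heck reaction with 6 gives the stilbene diaryl ketone F1, and forcing condensation with hydrazine hydrate (n-BuOH, AcOH cat., 110 °C, Ar) gives 11.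

## Further compounds

F1 | step 4 | {2,6-bis[(3,4-dimethoxyphenyl)methoxy]-4-[(E)-2-(3,4-dimethoxyphenyl)ethenyl]phenyl}(3,5-dimethoxyphenyl)methanone | O=C(c1cc(OC)cc(OC)c1)c1c(OCc2ccc(OC)c(OC)c2)cc(/C=C/c2ccc(OC)c(OC)c2)cc1OCc1ccc(OC)c(OC)c1
F2 | step 4 | 2-(3,4-dimethoxyphenyl)-3-(3,5-dimethoxyphenyl)-4-[(3,4-dimethoxyphenyl)methoxy]-6-[(E)-2-(3,4-dimethoxyphenyl)ethenyl]-2,3-dihydro-1-benzofuran-3-ol (racemic, C2/C3 diastereomer mixture) | COc1cc(OC)cc(C2(O)c3c(OCc4ccc(OC)c(OC)c4)cc(/C=C/c4ccc(OC)c(OC)c4)cc3OC2c2ccc(OC)c(OC)c2)c1
F3 | step 4 | rac-(2R*,3S*)-2-(3,4-dimethoxyphenyl)-3-(3,5-dimethoxyphenyl)-4-[(3,4-dimethoxyphenyl)methoxy]-6-[(E)-2-(3,4-dimethoxyphenyl)ethenyl]-2,3-dihydro-1-benzofuran (racemate of 13, relative configuration shown) | COc1cc(OC)cc([C@H]2c3c(OCc4ccc(OC)c(OC)c4)cc(/C=C/c4ccc(OC)c(OC)c4)cc3O[C@H]2c2ccc(OC)c(OC)c2)c1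
F4 | step 5 | (2S,3S)-2-(3,4-dimethoxyphenyl)-3-(3,5-dimethoxyphenyl)-6-[(E)-2-(3,4-dimethoxyphenyl)ethenyl]-2,3-dihydro-1-benzofuran-4-ol | COc1cc(OC)cc([C@H]2c3c(O)cc(/C=C/c4ccc(OC)c(OC)c4)cc3O[C@@H]2c2ccc(OC)c(OC)c2)c1
F5 | step 3 | 3,5-dimethoxyphenylmagnesium bromide | COc1cc(OC)cc([Mg]Br)c1
F6 | step 3 | (4-bromo-2,6-difluorophenyl)(3,5-dimethoxyphenyl)methanone | O=C(c1cc(OC)cc(OC)c1)c1c(F)cc(Br)cc1F
F7 | step 3 | {4-bromo-2,6-bis[(3,4-dimethoxyphenyl)methoxy]phenyl}(3,5-dimethoxyphenyl)methanone | O=C(c1cc(OC)cc(OC)c1)c1c(OCc2ccc(OC)c(OC)c2)cc(Br)cc1OCc1ccc(OC)c(OC)c1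
A1 | alternative 1 | piceatannol, 4-[(E)-2-(3,5-dihydroxyphenyl)ethenyl]benzene-1,2-diol | Oc1cc(O)cc(/C=C/c2ccc(O)c(O)c2)c1
A2 | alternative 2 | methyl 2-(3,4-dimethoxyphenyl)-3-(3,5-dimethoxyphenyl)-4-methoxy-1-benzofuran-6-carboxylate | COC(=O)c1cc(OC)c2c(c1)oc(-c1ccc(OC)c(OC)c1)c2-c1cc(OC)cc(OC)c1
A3 | alternative 3 | 5-bromo-2-[(3,5-dimethoxyphenyl)(hydroxy)methyl]benzene-1,3-diol (racemic) | COc1cc(OC)cc(C(O)c2c(O)cc(Br)cc2O)c1
A4 | alternative 3 | [(3,4-dimethoxyphenyl)methyl]dimethylsulfonium bromide | COc1ccc(C[S+](C)C)cc1OC.[Br-]
A5 | alternative 3 | 3-bromo-6-[(3,5-dimethoxyphenyl)methylidene]-5-hydroxycyclohexa-2,4-dien-1-one | O=C1C=C(Br)C=C(O)C1=Cc1cc(OC)cc(OC)c1
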